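**Plan**
1. Retrosynthesis: the 7-OH comes from an acetate. Pyranone ring C is cut at C3=C4 and O1–C2 (Perkin–Oglialoro) into 2,4-dihydroxy-6-methoxybenzaldehyde and a chroman-6-ylacetic acid. The CH2CO2H chain goes back to an acetyl group, and the chroman 5-OMe to a chelated OH.
2. Dihydropyran ring D is then cut at C4–C3 and O1–C2 in one stroke into isobutene and an ortho-quinone methide. The C4a–C4 bond is cut last (Mannich), which leads to 2,4-dihydroxyacetophenone.
3. Enabling feature: in ring D the ether oxygen O1 on C8a stands ortho to the benzylic C4H2 on C4a, so O1–C8a–C4a–C4 is a masked heterodiene O=C–C=CH2 and C3H2–C2(CH3)2 is isobutene. C4a lies between the oxygen-bearing carbons C5 and C8a of a resorcinol, which is the site where a chelated 2,4-dihydroxyaryl ketone is aminomethylated.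
4. Helpers: NMe2 is the leaving group and is lost in the event. The acetyl group chelates the future 5-OH so that only the other oxygen closes ring D, and its two carbons later become C3 and C2 of the coumarin. The 7-acetate is put on by the Perkin medium and removed last.
5. Forward order: ring B (bought) → ring D (step 2) → side chain (steps 3–5) → rings A and C joined on (step 6) → deacetylation (step 7).
6. Stereochemistry: the target has no stereocentre and no open-chain double bond, so nothing has to be set.

Key step: step 2

Assumption: 2,4-dihydroxy-6-methoxybenzaldehyde is taken as a catalogue compound, like 2,4-dihydroxyacetophenone and isobutene.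

**Route**

Step 1
Reactants: 1 resacetophenone (2,4-dihydroxyacetophenone)
Product: 2 Mannich base 3-[(dimethylamino)methyl]-2,4-dihydroxyacetophenone
Conditions: CH2(NMe2)2 (1.1 equiv), 1,4-dioxane, 100 °C
Reagents that add atoms: bis(dimethylamino)methane CN(C)CN(C)C
Why: Phenolic Mannich aminomethylation, which in chelated 2,4-dihydroxyaryl ketones should take place at C3 between the two hydroxyl groups, as in the 8-substitution of 7-hydroxychromones and 7-hydroxycoumarins.

Step 2
Reactants: 2 Mannich base 3-[(dimethylamino)methyl]-2,4-dihydroxyacetophenone; 3 isobutene (2-methylpropene)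
Product: 5 chroman ketone 6-acetyl-5-hydroxy-2,2-dimethylchroman, via ortho-quinone methide 4 (not isolated)
Conditions: isobutene (large excess, condensed in), DMF, 155 °C, sealed steel autoclave
Reagents that add atoms: none
Why: Heating the internally hydrogen-bonded Mannich base 2 expels dimethylamine by retro-Michael elimination and unmasks ortho-quinone methide 4, whose heterodiene O=C4–C3=CH2 (acetophenone numbering) adds isobutene 3 in an inverse-electron-demand hetero-Diels–Alder reaction that restores the aromatic sextet. The closest known reaction type is the thermal chroman synthesis from phenolic Mannich bases (or from a phenol, formaldehyde and a secondary amine) and 1,1-disubstituted alkenes at 150–200 °C. Ring D is closed as the six-membered ring of an intermolecular [4+2] cycloaddition, and the C4–C3 and O1–C2 bonds (chroman numbering) arise in the same asynchronous event. No stereocentre is created, since C2 carries two methyl groups. Orientation is secured by polarity: the nucleophilic CH2 terminus of isobutene bonds to the electrophilic exocyclic methylene while positive charge builds on the tertiary carbon that oxygen takes, so only the 2,2-dimethyl isomer should form. The choice between the two phenolic oxygens is secured by the acetyl group, which holds the neighbouring hydroxyl in a chelate in 4 as in 5 and leaves the para oxygen as the heterodiene terminus, while a large excess of isobutene at high dilution of 2 should suppress self-condensation of 4.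

Step 3
Reactants: 5 chroman ketone 6-acetyl-5-hydroxy-2,2-dimethylchroman
Product: 6 methyl ether 6-acetyl-5-methoxy-2,2-dimethylchroman
Conditions: MeI (excess), K2CO3, acetone, reflux
Reagents that add atoms: iodomethane CI
Why: Williamson O-methylation of the only phenol, which as a chelated hydroxyl needs excess MeI and heat but has no competing nucleophilic site under carbonate conditions.

Step 4
Reactants: 6 methyl ether 6-acetyl-5-methoxy-2,2-dimethylchroman
Product: 7 thiomorpholide 2-(5-methoxy-2,2-dimethylchroman-6-yl)-1-(morpholin-4-yl)ethanethione
Conditions: S8, morpholine, TsOH·H2O (cat.), 130 °C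
Reagents that add atoms: sulfur S1SSSSSSS1; morpholine C1COCCN1
Why: Willgerodt–Kindler reaction, the standard way from ortho-methoxyacetophenones to arylacetic acid derivatives, in which the oxidised function moves to the chain terminus and the aryl ethers and chroman ring are left untouched.

Step 5
Reactants: 7 thiomorpholide 2-(5-methoxy-2,2-dimethylchroman-6-yl)-1-(morpholin-4-yl)ethanethione
Product: 8 acid 2-(5-methoxy-2,2-dimethylchroman-6-yl)acetic acid
Conditions: NaOH, EtOH/H2O, reflux; then HCl (aq)
Reagents that add atoms: sodium hydroxide [Na+].[OH-]; water O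
Why: Alkaline thioamide hydrolysis, the usual second stage of the Willgerodt–Kindler sequence, to which the methyl ether and the chroman ether are inert.

Step 6
Reactants: 8 acid 2-(5-methoxy-2,2-dimethylchroman-6-yl)acetic acid; 9 aldehyde 2,4-dihydroxy-6-methoxybenzaldehyde
Product: 11 coumarin acetate 7-acetoxy-5-methoxy-3-(5-methoxy-2,2-dimethylchroman-6-yl)coumarin, via aryl ester 10 (not isolated)
Conditions: Ac2O, Et3N, 120 °C
Reagents that add atoms: acetic anhydride CC(=O)OC(C)=O
Why: Perkin–Oglialoro condensation, in which Ac2O activates acid 8 and acetylates the para hydroxyl, the arylacetyl group is passed to the only hydroxyl ortho to the formyl group, and intramolecular aldol condensation of ester 10 followed by dehydration closes ring C.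

Step 7
Reactants: 11 coumarin acetate 7-acetoxy-5-methoxy-3-(5-methoxy-2,2-dimethylchroman-6-yl)coumarin
Product: 12 target 7-hydroxy-5-methoxy-3-(5-methoxy-2,2-dimethylchroman-6-yl)coumarin
Conditions: HCl (cat.), MeOH, reflux
Reagents that add atoms: none
Why: Acid-catalysed methanolysis (transesterification) of the aryl acetate, under which the coumarin lactone, both aryl methyl ethers and the chroman are stable.

**Compound list**
1 | resacetophenone (2,4-dihydroxyacetophenone) | CC(=O)c1ccc(O)cc1O | starting material
2 | Mannich base 3-[(dimethylamino)methyl]-2,4-dihydroxyacetophenone | CC(=O)c1ccc(O)c(CN(C)C)c1O | intermediate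
3 | isobutene (2-methylpropene) | CC(C)=C | starting material
4 | ortho-quinone methide 4-acetyl-3-hydroxy-2-methylidenecyclohexa-3,5-dien-1-one | CC(=O)C1=C(O)C(=C)C(=O)C=C1 | intermediate
5 | chroman ketone 6-acetyl-5-hydroxy-2,2-dimethylchroman | CC(=O)c1ccc2OC(C)(C)CCc2c1O | intermediate
6 | methyl ether 6-acetyl-5-methoxy-2,2-dimethylchroman | CC(=O)c1ccc2OC(C)(C)CCc2c1OC | intermediate
7 | thiomorpholide 2-(5-methoxy-2,2-dimethylchroman-6-yl)-1-(morpholin-4-yl)ethanethione | COc1c(CC(=S)N3CCOCC3)ccc2OC(C)(C)CCc12 | intermediate
8 | acid 2-(5-methoxy-2,2-dimethylchroman-6-yl)acetic acid | COc1c(CC(=O)O)ccc2OC(C)(C)CCc12 | intermediate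
9 | aldehyde 2,4-dihydroxy-6-methoxybenzaldehyde | COc1cc(O)cc(O)c1C=O | starting material
10 | aryl ester 5-acetoxy-2-formyl-3-methoxyphenyl 2-(5-methoxy-2,2-dimethylchroman-6-yl)acetate | COc1c(CC(=O)Oc3cc(OC(C)=O)cc(OC)c3C=O)ccc2OC(C)(C)CCc12 | intermediate
11 | coumarin acetate 7-acetoxy-5-methoxy-3-(5-methoxy-2,2-dimethylchroman-6-yl)coumarin | COc1c(-c3cc4c(OC)cc(OC(C)=O)cc4oc3=O)ccc2OC(C)(C)CCc12 | intermediate
12 | target 7-hydroxy-5-methoxy-3-(5-methoxy-2,2-dimethylchroman-6-yl)coumarin (CNP0139207.0) | COc1c(-c2cc3c(OC)cc(O)cc3oc2=O)ccc2c1CCC(C)(C)O2 | target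

**Step count**
Total step count: 7. Longest linear sequence: 7 steps (1 → 12). Aldehyde 9 enters as bought.

**Steps most likely to fail**

Step 2. Self-condensation of the quinone methide, or its recapture by dimethylamine, may outrun cycloaddition to a volatile and only moderately nucleophilic alkene. Ring closure through the chelated oxygen may also compete. The fallback sets out from 1 and builds ring D at the chromene oxidation level. Condensation of 1 with 3-methylbut-2-enal (pyridine, 140 °C) proceeds by aldol-type attack at C3, dehydration and oxa-6π electrocyclisation. It should give 1-(5-hydroxy-2,2-dimethyl-2H-chromen-6-yl)ethanone F1. Hydrogenation of its C3=C4 bond (H2, Pd/C, EtOAc) comes back to the route at 5.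

Step 4. Thioamide formation may be sluggish on a hindered, electron-rich ortho-methoxy ketone. Tar formation, or demethylation of the aryl methyl ether by sulfur nucleophiles at 130 °C, may also occur. The fallback sets out from 6 and replaces the chain walk by an oxidative 1,2-aryl migration. PhI(OAc)2, HC(OMe)3 and H2SO4 in MeOH at 60 °C should give methyl 2-(5-methoxy-2,2-dimethylchroman-6-yl)acetate F2. Saponification (LiOH, THF/H2O, then acid) comes back to the route at 8.

Step 6. Plain O-acetylation of both phenols may outcompete transfer of the hindered arylacetyl group. The aldol closure onto a doubly ortho-substituted, electron-rich aldehyde may be slow, and acetate may be built in instead of arylacetate. The fallback sets out from 9 and 8 and separates the events under an orthogonal protecting group.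
- Selective benzylation of the unchelated hydroxyl of 9 (BnBr, KHCO3, MeCN) should give 4-(benzyloxy)-2-hydroxy-6-methoxybenzaldehyde F3.
- Esterification with 8 (EDC·HCl, DMAP, CH2Cl2) should give 5-(benzyloxy)-2-formyl-3-methoxyphenyl 2-(5-methoxy-2,2-dimethylchroman-6-yl)acetate F4.
- Intramolecular Knoevenagel-type condensation (DBU, MeCN, 60 °C) should give 7-(benzyloxy)-5-methoxy-3-(5-methoxy-2,2-dimethylchroman-6-yl)coumarin F5.
- Hydrogenolysis (H2, Pd/C, EtOAc) comes back to the route at 12.

**Further compounds**
F1 | step 2 | 1-(5-hydroxy-2,2-dimethyl-2H-chromen-6-yl)ethanone | CC(=O)c1ccc2OC(C)(C)C=Cc2c1O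
F2 | step 4 | methyl 2-(5-methoxy-2,2-dimethylchroman-6-yl)acetate | COC(=O)Cc1ccc2OC(C)(C)CCc2c1OC
F3 | step 6 | 4-(benzyloxy)-2-hydroxy-6-methoxybenzaldehyde | COc1cc(OCc2ccccc2)cc(O)c1C=O
F4 | step 6 | 5-(benzyloxy)-2-formyl-3-methoxyphenyl 2-(5-methoxy-2,2-dimethylchroman-6-yl)acetate | COc1c(CC(=O)Oc3cc(OCc4ccccc4)cc(OC)c3C=O)ccc2OC(C)(C)CCc12
F5 | step 6 | 7-(benzyloxy)-5-methoxy-3-(5-methoxy-2,2-dimethylchroman-6-yl)coumarin | COc1c(-c3cc4c(OC)cc(OCc5ccccc5)cc4oc3=O)ccc2OC(C)(C)CCc12
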